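All runs were computed for an exercise, noise included.

The right-handed substrate is the slow one: in Thursday's first reading, right-handed product stood lower at 9.6%, against 21.2% of left-handed product.

common to all: left-handed substrate 0.25 M; right-handed substrate 0.25 M; catalyst 5 mol%
- Thursday's: coupling partner 3 equiv; run made earlier
- Wednesday's: coupling partner 1.5 equiv; run made earlier
- Saturday's: coupling partner 2.2 equiv; run made earlier
- north: coupling partner 3.00 equiv; everything together in a closed stirred flask, run for 3.0 h; time 3.0 h
- south-east: coupling partner 3.00 equiv; one stirred flow tank at steady state, fed with the mixture as stated, mean residence time 30.0 h
- south-west: coupling partner 3.00 equiv (fed, over 1.50 h); all but coupling partner at the start; coupling partner goes in evenly over 1.50 h, the run ends at 3.0 h; time 3.0 h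
- west: coupling partner 3.00 equiv; a single well-mixed tank run continuously and read at steady state, 3.0 h in it on average

| run | time / h | left-handed product / % | right-handed product / % |
|---|---|---|---|
| Thursday's | 0.200 | 21.2 | 9.6 |
| Thursday's | 0.667 | 39.9 | 22.4 |
| Thursday's | 1.00 | 45.9 | 26.8 |
| Thursday's | 1.50 | 51.0 | 31.1 |
| Thursday's | 2.50 | 54.8 | 36.1 |
| Thursday's | 3.00 | 56.4 | 37.5 |
| Wednesday's | 0.200 | 12.6 | 4.9 |
| Wednesday's | 0.333 | 17.6 | 8.1 |
| Wednesday's | 0.500 | 22.3 | 10.0 |
| Wednesday's | 0.833 | 28.8 | 14.0 |
| Wednesday's | 1.33 | 35.1 | 17.2 |
| Wednesday's | 2.50 | 42.2 | 21.1 |
| Saturday's | 0.417 | 26.1 | 12.4 |
| Saturday's | 0.833 | 37.6 | 19.5 |
| Saturday's | 1.33 | 43.5 | 23.9 |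
| Saturday's | 1.50 | 45.0 | 25.1 |
| Saturday's | 2.00 | 48.7 | 27.4 |
| Saturday's | 2.50 | 51.3 | 29.0 |

(each reading ± 0.3 percentage points)

- the set-up with the highest share of left-handed product in all that became left-handed product or right-handed product, at the outlet or at the end ("none" if the first two lie within 2 percentage points) (north / south-east / south-west / west / none)
- share of left-handed product in all that became left-handed product or right-handed product, at the outlet or at the end, north
- share of left-handed product in all that became left-handed product or right-handed product, at the outlet or at the end, south-east
- share of left-handed product in all that became left-handed product or right-handed product, at the outlet or at the end, south-west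
- share of left-handed product in all that became left-handed product or right-handed product, at the outlet or at the end, west

- catalyst is single-handed; left-handed substrate and right-handed substrate are mirror images of each other, charged as a racemate, each of them at the stated concentration
- the stated concentrations are those of everything mixed, before any reaction; amounts are the same in each set-up
- the feed brings no volume worth counting
- the earlier runs were made in a closed, stirred flask

I read Thursday's first reading as a pseudo-first-order decay of each hand, with partner in excess. The left-handed substrate's time constant came to 0.363 h. The right-handed substrate's came to 0.938 h, longer by a reading of the selectivity factor of 2.58. Wednesday's first reading, with half the partner, gave a left-handed time constant 1.90 times as long, so I took both time constants to go inversely with partner.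

Thursday's left-handed product reached 56.4% of both hands charged, more than the left-handed substrate's share of the charge, so right-handed substrate must have turned into left-handed substrate by racemization. During the gap of 0.575 h between Thursday's two time constants, racemization can refill the left-handed substrate. I took the lead, meaning left-handed minus right-handed product as a fraction of both, to scale with that gap. The lead times the partner equivalents should then hold steady late in a closed flask. I called this the lead constant: 0.604 equiv from Thursday's last reading. Saturday's last reading gave 0.611 equiv. Wednesday's last reading, at 1.5 equiv, gave 0.500 equiv, so I held the constant for the two higher loadings and upward.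

Thursday's recipe is north's, so I put north at 60.1%. I reckoned neither the tanks nor the fed flask with this constant.

The forecast gave north 60.1%, south-east 62.3%, south-west 62.3%, west 62.3% and best none: “The top set-ups lie within 2 points, so best is none.”

The simulation gave north 60.3%, south-east 61.9%, south-west 61.8%, west 62.0% and best none.

    coupling partner + catalyst + left-handed substrate → catalyst + left-handed product (k = 330 L² mol⁻² h⁻¹)
    left-handed substrate ⇌ right-handed substrate (k = 0.370 h⁻¹)
    coupling partner + catalyst + right-handed substrate → catalyst + right-handed product (k = 130 L² mol⁻² h⁻¹)

North's result makes the lead constant 0.617 equiv, beside the 0.604 equiv I read. A neighbouring flask is north with 12.0 equiv of partner. There the constant gives a lead of 0.0503, so a share of 52.5%. That flask ended with 0% of the left-handed substrate and 0% of the right-handed substrate, and its share was 52.3%: left-handed product 52.3%, right-handed product 47.7%.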